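The 1,2-dioxane is taken apart at its only ring methylene, C5, which lies between the two ethyl-bearing carbons C4 and C6; C6 also carries a ring oxygen and the exocyclic carbon C7. C3–C4–C5–C6–C7 and one oxygen are therefore folded into a temporary δ-lactone, closed at C4=C5 by ring-closing metathesis of an acyclic diene: the 2-ethylacrylate of a tertiary vinyl carbinol of fixed C6 configuration. In one operation this builds the C3–C7 backbone and sets the C6 hydroxyl allylic to the new bond, so that directed hydrogenation sets C4. That oxygen later leaves C6 with inversion as hydrogen peroxide closes the peroxide ring; peroxycarbenium alkylation and iodo-Wittig/Negishi steps add the side chains.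

Key step: step 5

Remark on the chemistry: atom numbers are those of the target (C1 carboxyl carbon; C3, C4, C5, C6 ring carbons; C7=C8 and C11=C12 alkenes; C10 side-chain stereocentre); the C4–C5 bond is made as C4=C5 in step 5 and saturated in step 6.

Step 1
Reactants: 1 2-methylidenebutanal (2-ethylacrolein)
Product: 2 2-methylidenebutan-1-ol
Conditions: NaBH4, CeCl3·7H2O, MeOH, 0 °C
Reagents that add atoms: none
Why: Luche 1,2-reduction of the enal carbonyl should leave the 1,1-disubstituted alkene untouched; no stereocentre is formed.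

Step 2
Reactants: 2 2-methylidenebutan-1-ol
Product: 3 [(2R)-2-ethyloxiran-2-yl]methanol
Conditions: Ti(OiPr)4 (5 mol%), D-(−)-diethyl tartrate (6 mol%), t-BuOOH, 4 Å MS, CH2Cl2, −20 °C
Reagents that add atoms: tert-butyl hydroperoxide CC(C)(C)OO
Why: Katsuki–Sharpless asymmetric epoxidation of a 2-substituted allylic alcohol, in which the D-(−)-tartrate–titanium complex delivers oxygen to the alkene face that gives the (R)-epoxide and so fixes the future C6.

Step 3
Reactants: 3 [(2R)-2-ethyloxiran-2-yl]methanol
Product: 4 (2S)-2-ethylbut-3-ene-1,2-diol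
Conditions: Me3S+ I− (3.5 equiv), n-BuLi (3.4 equiv), THF, −10 °C → rt
Reagents that add atoms: trimethylsulfonium iodide C[S+](C)C.[I-]
Why: One-carbon homologation of an epoxide to an allylic alcohol with dimethylsulfonium methylide (attack at the unsubstituted epoxide carbon, then ylide-mediated β-elimination of Me2S); no bond to C6 is broken and the Payne rearrangement of the alkoxide is degenerate, so the stereocentre should be carried over unchanged.

Step 4
Reactants: 4 (2S)-2-ethylbut-3-ene-1,2-diol; 5 2-methylidenebutanoic acid (2-ethylacrylic acid)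
Product: 6 [(2S)-2-ethyl-2-hydroxybut-3-en-1-yl] 2-methylidenebutanoate
Conditions: DCC, DMAP (cat.), CH2Cl2, 0 °C → rt
Reagents that add atoms: none
Why: Steglich esterification should acylate only the primary hydroxyl, the tertiary allylic one being too hindered, and creates no stereocentre.

Step 5
Reactants: 6 [(2S)-2-ethyl-2-hydroxybut-3-en-1-yl] 2-methylidenebutanoate
Product: 7 (5S)-3,5-diethyl-5-hydroxy-5,6-dihydro-2H-pyran-2-one
Conditions: second-generation Grubbs catalyst RuCl2(=CHPh)(H2IMes)(PCy3) (5 mol%), toluene (0.01 M), 80 °C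
Reagents that add atoms: none
Why: Ring-closing olefin metathesis: the ruthenium alkylidene should load at the monosubstituted vinyl group on C6 and then engage the 1,1-disubstituted acrylate alkene through a metallacyclobutane, expelling ethene. The closest known reaction type is the ring-closing metathesis of acrylate and methacrylate esters of homoallylic alcohols to 5,6-dihydropyran-2-ones. One ring is closed, the six-membered unsaturated δ-lactone (C3, C4, C5, C6, C7 and the ester oxygen), by forming the C4=C5 bond, whose σ-component is the C4–C5 bond of the target. No stereocentre is created and C6 is not touched; the ring instead holds the C6 hydroxyl allylic to the new alkene and on one of its faces, which is the control element for C4 in step 6. The step needs cyclisation to win over cross-metathesis oligomers, which high dilution and the favourable ring size should secure, and it needs the catalyst to tolerate the free allylic alcohol, which as a tertiary carbinol cannot isomerise to a ketone.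

Step 6
Reactants: 7 (5S)-3,5-diethyl-5-hydroxy-5,6-dihydro-2H-pyran-2-one
Product: 8 (3S,5S)-3,5-diethyl-5-hydroxyoxan-2-one
Conditions: H2 (1 atm), [Ir(cod)(PCy3)(py)]PF6 (5 mol%), CH2Cl2, rt
Reagents that add atoms: none
Why: Hydroxyl-directed homogeneous hydrogenation: the cationic iridium centre binds the C6 hydroxyl and should deliver both hydrogens to the alkene face syn to it (also the face opposite the larger ethyl group), which sets C4 with its hydrogen cis to the hydroxyl and its ethyl cis to the C6 ethyl.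

Step 7
Reactants: 8 (3S,5S)-3,5-diethyl-5-hydroxyoxan-2-one
Product: 9 (2S,4S)-2-ethyl-4-hydroxy-4-(hydroxymethyl)-N-methoxy-N-methylhexanamide
Conditions: MeNH(OMe), AlMe3, CH2Cl2, 0 °C → rt
Reagents that add atoms: N,O-dimethylhydroxylamine CNOC
Why: Aminolysis of the δ-lactone by the aluminium amide formed from AlMe3 and the amine (Weinreb amide formation) should open the ring without enolising C4 and free the primary C7 hydroxyl.

Step 8
Reactants: 9 (2S,4S)-2-ethyl-4-hydroxy-4-(hydroxymethyl)-N-methoxy-N-methylhexanamide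
Product: 11 (2S)-2-{[(2S)-2-ethyloxiran-2-yl]methyl}-N-methoxy-N-methylbutanamide, via primary tosylate 10 (not isolated)
Conditions: TsCl, Et3N, DMAP (cat.), CH2Cl2, 0 °C; then K2CO3, MeOH, rt
Reagents that add atoms: none
Why: Selective sulfonylation of the primary hydroxyl followed by intramolecular Williamson displacement (3-exo-tet) by the tertiary alkoxide should give the epoxide; the C6–O bond is retained, so C6 keeps its configuration.

Step 9
Reactants: 11 (2S)-2-{[(2S)-2-ethyloxiran-2-yl]methyl}-N-methoxy-N-methylbutanamide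
Product: 12 (2S)-2-{[(2S)-2-ethyloxiran-2-yl]methyl}butanal
Conditions: i-Bu2AlH (1.2 equiv), THF, −78 °C
Reagents that add atoms: none
Why: Partial reduction of the Weinreb amide through its chelated tetrahedral aluminium intermediate should stop at the aldehyde, and at −78 °C neither the epoxide nor the α-stereocentre C4 should be affected.

Step 10
Reactants: 12 (2S)-2-{[(2S)-2-ethyloxiran-2-yl]methyl}butanal
Product: 15 (1R,4S,8S)-1,8-diethyl-2,3,5-trioxabicyclo[2.2.2]octane, via hydroperoxy hemiacetal 13 (not isolated), via dioxanol 14 (not isolated)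
Conditions: H2O2 (anhydrous, in Et2O), H3PMo12O40 (cat.), MgSO4, Et2O, 0 °C → rt
Reagents that add atoms: hydrogen peroxide OO
Why: Perhydrolysis cascade of known reaction types: hydrogen peroxide adds to the aldehyde, the hydroperoxy group opens the acid-activated 2,2-disubstituted epoxide at its tertiary carbon in a 6-exo, SN2-like manner (molybdenum-acid-catalysed perhydrolysis at the more substituted carbon), which should close the 1,2-dioxane and invert C6 to its final configuration, and the released C7 hydroxyl then acetalises the peroxy-hemiacetal so that C3 is locked in the bicyclic peroxyacetal.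

Step 11
Reactants: 15 (1R,4S,8S)-1,8-diethyl-2,3,5-trioxabicyclo[2.2.2]octane
Product: 16 methyl 2-[(3S,4S,6R)-4,6-diethyl-6-(hydroxymethyl)-1,2-dioxan-3-yl]acetate
Conditions: TiCl4, 1-(tert-butyldimethylsilyloxy)-1-methoxyethene, CH2Cl2, −78 °C
Reagents that add atoms: 1-(tert-butyldimethylsilyloxy)-1-methoxyethene C=C(OC)O[Si](C)(C)C(C)(C)C
Why: Lewis-acid substitution of a peroxyacetal through a peroxycarbenium ion (Mukaiyama-type addition of a silyl ketene acetal): TiCl4 should bind the more basic ether oxygen, the C3–O–C7 bridge should open, and the nucleophile should attack C3 axially, on the face opposite the departing oxygen, in the half-chair that has both ethyl groups equatorial, which sets C3 cis to the C4 ethyl.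

Step 12
Reactants: 16 methyl 2-[(3S,4S,6R)-4,6-diethyl-6-(hydroxymethyl)-1,2-dioxan-3-yl]acetate
Product: 17 methyl 2-[(3S,4S,6R)-4,6-diethyl-6-formyl-1,2-dioxan-3-yl]acetate
Conditions: Dess–Martin periodinane, CH2Cl2, 0 °C → rt
Reagents that add atoms: none
Why: Dess–Martin oxidation of the neopentyl-type primary alcohol is neutral and mild, so the peroxide and the ester should survive, and the aldehyde has no α-hydrogen and cannot epimerise.

Step 13
Reactants: 18 (2E)-pent-2-enal
Product: 19 (3R,4E)-hept-4-en-3-ol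
Conditions: Et2Zn, (2R)-(+)-3-exo-(dimethylamino)isoborneol (5 mol%), toluene, 0 °C
Reagents that add atoms: diethylzinc CC[Zn]CC
Why: Amino-alcohol-catalysed enantioselective 1,2-addition of diethylzinc to the enal; the (2R)-ligand–zinc complex shields one aldehyde face and should give the (R)-allylic alcohol.

Step 14
Reactants: 19 (3R,4E)-hept-4-en-3-ol
Product: 21 ethyl (3R,4E)-3-ethylhept-4-enoate, via ketene acetal 20 (not isolated)
Conditions: MeC(OEt)3, EtCO2H (cat.), 140 °C, EtOH distilled off
Reagents that add atoms: triethyl orthoacetate CCOC(C)(OCC)OCC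
Why: Johnson–Claisen rearrangement: the ketene acetal formed in the flask should rearrange through a chair transition state with the carbinol ethyl group equatorial, which gives the (E)-alkene and transfers the carbinol configuration suprafacially to the new C10 stereocentre (R).

Step 15
Reactants: 21 ethyl (3R,4E)-3-ethylhept-4-enoate
Product: 22 (3R,4E)-3-ethylhept-4-en-1-ol
Conditions: LiAlH4, Et2O, 0 °C
Reagents that add atoms: none
Why: Hydride reduction of the ester to the primary alcohol should leave the isolated alkene and the C10 stereocentre untouched.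

Step 16
Reactants: 22 (3R,4E)-3-ethylhept-4-en-1-ol
Product: 23 (3E,5R)-5-ethyl-7-iodohept-3-ene
Conditions: I2, PPh3, imidazole, CH2Cl2, 0 °C → rt
Reagents that add atoms: iodine II
Why: Appel-type iodination converts the primary alcohol to the iodide by SN2 at a carbon that is not stereogenic.

Step 17
Reactants: 23 (3E,5R)-5-ethyl-7-iodohept-3-ene
Product: 24 [(3R,4E)-3-ethylhept-4-en-1-yl]triphenylphosphonium iodide
Conditions: PPh3, MeCN, 80 °C
Reagents that add atoms: triphenylphosphine c1ccc(cc1)P(c1ccccc1)c1ccccc1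
Why: SN2 quaternisation of triphenylphosphine by the primary iodide should give the phosphonium salt.

Step 18
Reactants: 24 [(3R,4E)-3-ethylhept-4-en-1-yl]triphenylphosphonium iodide; 17 methyl 2-[(3S,4S,6R)-4,6-diethyl-6-formyl-1,2-dioxan-3-yl]acetate
Product: 28 methyl 2-{(3S,4S,6R)-4,6-diethyl-6-[(1Z,4R,5E)-4-ethyl-2-iodoocta-1,5-dien-1-yl]-1,2-dioxan-3-yl}acetate, via ylide 25 (not isolated), via iodophosphonium iodide 26 (not isolated), via iodo ylide 27 (not isolated)
Conditions: 24, NaN(SiMe3)2, THF, −20 °C; I2, −78 °C; NaN(SiMe3)2, −78 → −20 °C; then 17, −78 °C → rt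
Reagents that add atoms: iodine II
Why: Wittig olefination with an α-iodo ylide (Stork–Zhao-type: the ylide is iodinated, deprotonated again and condensed with the aldehyde), which under kinetic, lithium-free conditions should give the (Z)-iodoalkene with iodine cis to C6; the aldehyde has no α-hydrogen, and the dialkyl peroxide and the ester should not be attacked by the ylide at low temperature.

Step 19
Reactants: 28 methyl 2-{(3S,4S,6R)-4,6-diethyl-6-[(1Z,4R,5E)-4-ethyl-2-iodoocta-1,5-dien-1-yl]-1,2-dioxan-3-yl}acetate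
Product: 29 methyl 2-{(3S,4S,6R)-4,6-diethyl-6-[(1E,4R,5E)-2,4-diethylocta-1,5-dien-1-yl]-1,2-dioxan-3-yl}acetate
Conditions: Et2Zn, PdCl2(dppf) (5 mol%), THF, rt
Reagents that add atoms: diethylzinc CC[Zn]CC
Why: Negishi coupling: oxidative addition of zerovalent palladium to the C–I bond, transmetalation from zinc and reductive elimination all proceed with retention at the alkene, so ethyl should take the place of iodine cis to C6 and give the (E)-trisubstituted alkene; dialkyl peroxides are known to tolerate palladium cross-coupling at room temperature.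

Step 20
Reactants: 29 methyl 2-{(3S,4S,6R)-4,6-diethyl-6-[(1E,4R,5E)-2,4-diethylocta-1,5-dien-1-yl]-1,2-dioxan-3-yl}acetate
Product: 30 2-{(3S,4S,6R)-4,6-diethyl-6-[(1E,4R,5E)-2,4-diethylocta-1,5-dien-1-yl]-1,2-dioxan-3-yl}acetic acid (plakortide N)
Conditions: LiOH, THF/H2O, 0 °C → rt; then 1 M HCl to pH 3
Reagents that add atoms: lithium hydroxide [Li+].[OH-]
Why: Saponification of the methyl ester with LiOH at low temperature, which related 1,2-dioxane esters tolerate, followed by acidification should give the acid without touching any stereocentre.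

Compound list

1 | 2-methylidenebutanal (2-ethylacrolein) | C=C(CC)C=O | starting material
2 | 2-methylidenebutan-1-ol | C=C(CC)CO | intermediate
3 | [(2R)-2-ethyloxiran-2-yl]methanol | OC[C@]1(CC)CO1 | intermediate
4 | (2S)-2-ethylbut-3-ene-1,2-diol | OC[C@](O)(CC)C=C | intermediate
5 | 2-methylidenebutanoic acid (2-ethylacrylic acid) | C=C(CC)C(=O)O | starting material
6 | [(2S)-2-ethyl-2-hydroxybut-3-en-1-yl] 2-methylidenebutanoate | C=C(CC)C(=O)OC[C@](O)(CC)C=C | intermediate
7 | (5S)-3,5-diethyl-5-hydroxy-5,6-dihydro-2H-pyran-2-one | O=C1OC[C@](O)(CC)C=C1CC | intermediate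
8 | (3S,5S)-3,5-diethyl-5-hydroxyoxan-2-one | O=C1OC[C@](O)(CC)C[C@@H]1CC | intermediate
9 | (2S,4S)-2-ethyl-4-hydroxy-4-(hydroxymethyl)-N-methoxy-N-methylhexanamide | CON(C)C(=O)[C@@H](CC)C[C@@](O)(CC)CO | intermediate
10 | (2S,4S)-2-ethyl-2-hydroxy-4-[methoxy(methyl)carbamoyl]hexyl 4-methylbenzenesulfonate | CON(C)C(=O)[C@@H](CC)C[C@@](O)(CC)COS(=O)(=O)c1ccc(C)cc1 | intermediate
11 | (2S)-2-{[(2S)-2-ethyloxiran-2-yl]methyl}-N-methoxy-N-methylbutanamide | CON(C)C(=O)[C@@H](CC)C[C@@]1(CC)CO1 | intermediate
12 | (2S)-2-{[(2S)-2-ethyloxiran-2-yl]methyl}butanal | O=C[C@@H](CC)C[C@@]1(CC)CO1 | intermediate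
13 | (2S)-2-{[(2S)-2-ethyloxiran-2-yl]methyl}-1-hydroperoxybutan-1-ol (C1 epimers) | OOC(O)[C@@H](CC)C[C@@]1(CC)CO1 | intermediate
14 | (4S,6R)-4,6-diethyl-6-(hydroxymethyl)-1,2-dioxan-3-ol (C3 epimers) | OC1OO[C@](CO)(CC)C[C@@H]1CC | intermediate
15 | (1R,4S,8S)-1,8-diethyl-2,3,5-trioxabicyclo[2.2.2]octane | C1O[C@H]2OO[C@]1(CC)C[C@@H]2CC | intermediate
16 | methyl 2-[(3S,4S,6R)-4,6-diethyl-6-(hydroxymethyl)-1,2-dioxan-3-yl]acetate | OC[C@@]1(CC)C[C@H](CC)[C@H](CC(=O)OC)OO1 | intermediate
17 | methyl 2-[(3S,4S,6R)-4,6-diethyl-6-formyl-1,2-dioxan-3-yl]acetate | O=C[C@@]1(CC)C[C@H](CC)[C@H](CC(=O)OC)OO1 | intermediate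
18 | (2E)-pent-2-enal | CC/C=C/C=O | starting material
19 | (3R,4E)-hept-4-en-3-ol | CC[C@@H](O)/C=C/CC | intermediate
20 | (3R,4E)-3-[(1-ethoxyethenyl)oxy]hept-4-ene | CC[C@@H](OC(=C)OCC)/C=C/CC | intermediate
21 | ethyl (3R,4E)-3-ethylhept-4-enoate | CC/C=C/[C@H](CC)CC(=O)OCC | intermediate
22 | (3R,4E)-3-ethylhept-4-en-1-ol | CC/C=C/[C@H](CC)CCO | intermediate
23 | (3E,5R)-5-ethyl-7-iodohept-3-ene | CC/C=C/[C@H](CC)CCI | intermediate
24 | [(3R,4E)-3-ethylhept-4-en-1-yl]triphenylphosphonium iodide | CC/C=C/[C@H](CC)CC[P+](c1ccccc1)(c1ccccc1)c1ccccc1.[I-] | intermediate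
25 | [(3R,4E)-3-ethylhept-4-en-1-ylidene](triphenyl)-λ5-phosphane | CC/C=C/[C@H](CC)CC=P(c1ccccc1)(c1ccccc1)c1ccccc1 | intermediate
26 | [(3R,4E)-3-ethyl-1-iodohept-4-en-1-yl]triphenylphosphonium iodide (C1 epimers) | CC/C=C/[C@H](CC)CC(I)[P+](c1ccccc1)(c1ccccc1)c1ccccc1.[I-] | intermediate
27 | [(3R,4E)-3-ethyl-1-iodohept-4-en-1-ylidene](triphenyl)-λ5-phosphane | CC/C=C/[C@H](CC)CC(I)=P(c1ccccc1)(c1ccccc1)c1ccccc1 | intermediate
28 | methyl 2-{(3S,4S,6R)-4,6-diethyl-6-[(1Z,4R,5E)-4-ethyl-2-iodoocta-1,5-dien-1-yl]-1,2-dioxan-3-yl}acetate | CC/C=C/[C@H](CC)C/C(I)=C/[C@@]1(CC)C[C@H](CC)[C@H](CC(=O)OC)OO1 | intermediate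
29 | methyl 2-{(3S,4S,6R)-4,6-diethyl-6-[(1E,4R,5E)-2,4-diethylocta-1,5-dien-1-yl]-1,2-dioxan-3-yl}acetate | CC/C=C/[C@H](CC)C/C(=C/[C@@]1(CC)C[C@H](CC)[C@H](CC(=O)OC)OO1)CC | intermediate
30 | 2-{(3S,4S,6R)-4,6-diethyl-6-[(1E,4R,5E)-2,4-diethylocta-1,5-dien-1-yl]-1,2-dioxan-3-yl}acetic acid (plakortide N) | CC/C=C/[C@H](CC)C/C(=C/[C@@]1(CC)C[C@H](CC)[C@H](CC(=O)O)OO1)CC | target

Total step count: 20.
Longest linear sequence: 15 steps (steps 1 to 12, then 18 to 20); the side chain takes steps 13 to 17.

Steps most likely to fail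

Step 10. The epoxide may open through a free tertiary cation, which would lose the configuration at C6, or it may rearrange under acid (Meinwald type); the free aldehyde may also be over-oxidised by hydrogen peroxide (Baeyer–Villiger type) or epimerise at C4 through its enol. The fallback introduces the peroxide one oxidation level earlier and closes the acetal stepwise. It sets out from epoxy amide 11. Molybdenum-catalysed perhydrolysis (H2O2 in Et2O, MoO2(acac)2) should open the epoxide at the tertiary carbon with inversion and give (2S,4R)-2-ethyl-4-hydroperoxy-4-(hydroxymethyl)-N-methoxy-N-methylhexanamide F1. Condensation with acetone (TsOH cat.) should mask the hydroperoxide and the C7 hydroxyl together as the trioxane (2S)-2-{[(6R)-6-ethyl-3,3-dimethyl-1,2,4-trioxan-6-yl]methyl}-N-methoxy-N-methylbutanamide F2. Reduction with i-Bu2AlH at −78 °C should give (2S)-2-{[(6R)-6-ethyl-3,3-dimethyl-1,2,4-trioxan-6-yl]methyl}butanal F3. Acid-catalysed transacetalisation, in which the aldehyde displaces acetone, should then come back to the route at 15.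

Step 11. The Lewis acid may ionise the peroxide C–O bond instead of the ether bridge, it may trigger heterolysis of the O–O bond (Hock/Criegee-type fragmentation), or the addition may show poor facial selectivity at C3. The fallback exchanges the bridge for an exocyclic methoxy leaving group, the established substrate class for peroxycarbenium alkylation. It sets out from 15. Acid-catalysed methanolysis (MeOH, PPTS) should give [(3R,5S)-3,5-diethyl-6-methoxy-1,2-dioxan-3-yl]methanol F4, and silylation (t-BuPh2SiCl, imidazole) should give tert-butyl{[(3R,5S)-3,5-diethyl-6-methoxy-1,2-dioxan-3-yl]methoxy}diphenylsilane F5. TMSOTf-catalysed reaction with the same silyl ketene acetal should give methyl 2-[(3S,4S,6R)-6-{[tert-butyl(diphenyl)silyl]oxymethyl}-4,6-diethyl-1,2-dioxan-3-yl]acetate F6. HF·pyridine should cleave the silyl ether and come back to the route at 16.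

Step 18. The bulky α-iodo ylide may add sluggishly to the neopentyl-type aldehyde, or the Z-selectivity may erode. The fallback builds the trisubstituted alkene by two stereospecific cross-couplings on a geminal dibromide. It sets out from aldehyde 17 and draws its zinc partner from ester 21. Ramirez dibromo-olefination of 17 (CBr4, PPh3, Zn) should give methyl 2-[(3S,4S,6R)-6-(2,2-dibromoethenyl)-4,6-diethyl-1,2-dioxan-3-yl]acetate F7. Saponification of 21 should give (3R,4E)-3-ethylhept-4-enoic acid F8; iododecarboxylation (PhI(OAc)2, I2, hν) should give (3E,5S)-5-(iodomethyl)hept-3-ene F9; zinc insertion should give [(2S,3E)-2-ethylhex-3-en-1-yl]zinc iodide F10. Negishi coupling of F7 with F10 (PdCl2(DPEphos)) should take place at the less hindered bromide trans to C6 and give methyl 2-{(3S,4S,6R)-6-[(1Z,4R,5E)-2-bromo-4-ethylocta-1,5-dien-1-yl]-4,6-diethyl-1,2-dioxan-3-yl}acetate F11. A second Negishi coupling with Et2Zn (Pd(PtBu3)2, retention) should come back to the route at 29.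

Further compounds

F1 | step 10 | (2S,4R)-2-ethyl-4-hydroperoxy-4-(hydroxymethyl)-N-methoxy-N-methylhexanamide | CON(C)C(=O)[C@@H](CC)C[C@](CC)(CO)OO
F2 | step 10 | (2S)-2-{[(6R)-6-ethyl-3,3-dimethyl-1,2,4-trioxan-6-yl]methyl}-N-methoxy-N-methylbutanamide | CON(C)C(=O)[C@@H](CC)C[C@]1(CC)COC(C)(C)OO1
F3 | step 10 | (2S)-2-{[(6R)-6-ethyl-3,3-dimethyl-1,2,4-trioxan-6-yl]methyl}butanal | O=C[C@@H](CC)C[C@]1(CC)COC(C)(C)OO1
F4 | step 11 | [(3R,5S)-3,5-diethyl-6-methoxy-1,2-dioxan-3-yl]methanol (C6 epimers) | COC1OO[C@](CO)(CC)C[C@@H]1CC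
F5 | step 11 | tert-butyl{[(3R,5S)-3,5-diethyl-6-methoxy-1,2-dioxan-3-yl]methoxy}diphenylsilane | COC1OO[C@](CO[Si](c2ccccc2)(c2ccccc2)C(C)(C)C)(CC)C[C@@H]1CC
F6 | step 11 | methyl 2-[(3S,4S,6R)-6-{[tert-butyl(diphenyl)silyl]oxymethyl}-4,6-diethyl-1,2-dioxan-3-yl]acetate | COC(=O)C[C@@H]1OO[C@](CO[Si](c2ccccc2)(c2ccccc2)C(C)(C)C)(CC)C[C@@H]1CC
F7 | step 18 | methyl 2-[(3S,4S,6R)-6-(2,2-dibromoethenyl)-4,6-diethyl-1,2-dioxan-3-yl]acetate | BrC(Br)=C[C@@]1(CC)C[C@H](CC)[C@H](CC(=O)OC)OO1
F8 | step 18 | (3R,4E)-3-ethylhept-4-enoic acid | CC/C=C/[C@H](CC)CC(=O)O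
F9 | step 18 | (3E,5S)-5-(iodomethyl)hept-3-ene | CC/C=C/[C@H](CC)CI
F10 | step 18 | [(2S,3E)-2-ethylhex-3-en-1-yl]zinc iodide | CC/C=C/[C@H](CC)C[Zn]I
F11 | step 18 | methyl 2-{(3S,4S,6R)-6-[(1Z,4R,5E)-2-bromo-4-ethylocta-1,5-dien-1-yl]-4,6-diethyl-1,2-dioxan-3-yl}acetate | CC/C=C/[C@H](CC)C/C(Br)=C/[C@@]1(CC)C[C@H](CC)[C@H](CC(=O)OC)OO1
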